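**Retrosynthetic overview**

1. Target ⇐ its tri-O-benzyl ether by hydrogenolysis. Rings A and B come from aromatic starting materials; ring C is the only ring made, and it is closed in the key step.
2. Key disconnection at O1–C8a and C3–C4 of ring C: a ring-B acid ArCH(OTBS)–CH(OMe)–CO2H and a ring-A 2-fluoroaroyl chloride are joined as a mixed anhydride (temporary tether). Nickel/photoredox CO2 extrusion makes C3–C4, then the unmasked C2 alkoxide displaces the ortho fluoride to make O1–C8a.
3. Enabling feature: the C4 carbonyl sits on ring A ortho to C8a and α to C3. One 2-fluoroaroyl unit is therefore the acyl donor for C3 and, once it is a ketone, the SNAr acceptor for O1. The only oxygen para to C8a (the C6 methoxy) is twisted out of conjugation by its two ortho neighbours, and the enolisable C3 settles trans to the C2 aryl group.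
4. C2 is set beforehand by an Evans glycolate syn-aldol on the ring-B aldehyde (from methoxyhydroquinone). The carboxyl group is a traceless handle, so the second aldol centre need not be controlled.
5. The ring-A acid chloride comes from 3,4,5-trimethoxyaniline: fluorodediazoniation, ortho-lithiation/formylation between F and OMe, ortho-demethylation/benzylation, oxidation.

Key step: step 13

Assumption: the target is the (2R,3R), 2,3-trans isomer; of the two C3 epimers of the ring-closed product the trans one (aryl and methoxy both equatorial) is taken to be the more stable, as is general for 3-oxygenated flavanones, and C3 is taken to equilibrate through the enol without opening ring C.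

**Route**

Step 1
Reactants: 1 2-methoxybenzene-1,4-diol (methoxyhydroquinone)
Product: 2 1,4-bis(benzyloxy)-2-methoxybenzene
Conditions: BnBr, K2CO3, DMF, 60 °C, under N2
Reagents that add atoms: benzyl bromide, BrCc1ccccc1
Why: Williamson ether synthesis on both phenols, with air excluded so that the hydroquinone is alkylated before it can oxidise.

Step 2
Reactants: 2 1,4-bis(benzyloxy)-2-methoxybenzene
Product: 4 2,5-bis(benzyloxy)-4-methoxybenzaldehyde, via iminium chloride 3 (not isolated)
Conditions: POCl3, DMF, 0 → 70 °C; then ice/H2O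
Reagents that add atoms: N,N-dimethylformamide, CN(C)C=O; water, O
Why: Vilsmeier–Haack formylation should go to the one position that is para to the methoxy group and ortho to a benzyloxy group (the usual site in 1,2,4-trialkoxybenzenes), and hydrolysis of iminium salt 3 frees the aldehyde.

Step 3
Reactants: 5 (S)-4-benzyloxazolidin-2-one; 6 methoxyacetyl chloride
Product: 8 (S)-4-benzyl-3-(2-methoxyacetyl)oxazolidin-2-one, via lithium oxazolidinide 7 (not isolated)
Conditions: n-BuLi, THF, −78 °C; then 6, −78 → 0 °C
Reagents that add atoms: none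
Why: N-acylation of the lithiated Evans auxiliary with an acid chloride, the standard entry to glycolate imides.

Step 4
Reactants: 8 (S)-4-benzyl-3-(2-methoxyacetyl)oxazolidin-2-one; 4 2,5-bis(benzyloxy)-4-methoxybenzaldehyde
Product: 10 (S)-4-benzyl-3-{(2S,3R)-3-[2,5-bis(benzyloxy)-4-methoxyphenyl]-3-hydroxy-2-methoxypropanoyl}oxazolidin-2-one, via boron enolate 9 (not isolated)
Conditions: Bu2BOTf, Et3N, CH2Cl2, −78 → 0 °C; then 4, −78 → 0 °C; H2O2, MeOH, pH 7 buffer, 0 °C
Reagents that add atoms: none
Why: Evans syn-aldol reaction, in which the Z boron enolate 9 reacts through a chair (Zimmerman–Traxler) transition state on the face away from the auxiliary benzyl group, setting the carbinol carbon R (the later C2) and the methoxy-bearing carbon S.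

Step 5
Reactants: 10 the syn-aldol adduct
Product: 11 (S)-4-benzyl-3-{(2S,3R)-3-[2,5-bis(benzyloxy)-4-methoxyphenyl]-3-[(tert-butyldimethylsilyl)oxy]-2-methoxypropanoyl}oxazolidin-2-one
Conditions: TBSOTf, 2,6-lutidine, CH2Cl2, −78 → 0 °C
Reagents that add atoms: tert-butyldimethylsilyl trifluoromethanesulfonate, CC(C)(C)[Si](C)(C)OS(=O)(=O)C(F)(F)F
Why: Silylation of the hindered benzylic alcohol with a silyl triflate and a hindered base, which blocks retro-aldol cleavage in step 6 and O-acylation in step 13.

Step 6
Reactants: 11 the silylated imide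
Product: 13 (2S,3R)-3-[2,5-bis(benzyloxy)-4-methoxyphenyl]-3-[(tert-butyldimethylsilyl)oxy]-2-methoxypropanoic acid, via peroxy acid 12 (not isolated)
Conditions: LiOH, H2O2, THF/H2O, 0 °C; then Na2SO3 (aq); 1 M HCl to pH 3, 0 °C
Reagents that add atoms: hydrogen peroxide, OO
Why: Hydroperoxide cleavage of the Evans imide at the exocyclic carbonyl, with sulfite reducing peroxy acid 12 to the acid; the cold, weakly basic medium should leave both stereocentres and the silyl ether intact.

Step 7
Reactants: 14 3,4,5-trimethoxyaniline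
Product: 16 5-fluoro-1,2,3-trimethoxybenzene, via diazonium fluoride 15 (not isolated)
Conditions: NaNO2, HF·pyridine, 0 °C; then 80 °C
Reagents that add atoms: hydrogen fluoride (as its pyridine complex), F
Why: Diazotisation and thermal fluorodediazoniation in HF·pyridine (Balz–Schiemann-type reaction) replace the amino group by fluorine, the methyl ethers being inert to the medium.

Step 8
Reactants: 16 5-fluoro-1,2,3-trimethoxybenzene
Product: 18 6-fluoro-2,3,4-trimethoxybenzaldehyde, via aryllithium 17 (not isolated)
Conditions: n-BuLi, THF, −78 °C; then DMF, −78 °C; aq HCl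
Reagents that add atoms: N,N-dimethylformamide, CN(C)C=O
Why: Directed ortho-metalation at the position flanked by fluorine and methoxy (the two such positions are equivalent by symmetry), with DMF trapping aryllithium 17 at −78 °C before it can lose LiF.

Step 9
Reactants: 18 6-fluoro-2,3,4-trimethoxybenzaldehyde
Product: 19 6-fluoro-2-hydroxy-3,4-dimethoxybenzaldehyde
Conditions: BCl3, CH2Cl2, −78 → 0 °C; then H2O
Reagents that add atoms: none
Why: Chelation-controlled demethylation, in which BCl3 bound to the aldehyde oxygen cleaves only the methoxy group ortho to the formyl group.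

Step 10
Reactants: 19 6-fluoro-2-hydroxy-3,4-dimethoxybenzaldehyde
Product: 20 2-(benzyloxy)-6-fluoro-3,4-dimethoxybenzaldehyde
Conditions: BnBr, K2CO3, DMF, rt
Reagents that add atoms: benzyl bromide, BrCc1ccccc1
Why: Williamson ether synthesis on the freed phenol, giving the later 5-hydroxyl a group that leaves in the final hydrogenolysis.

Step 11
Reactants: 20 2-(benzyloxy)-6-fluoro-3,4-dimethoxybenzaldehyde
Product: 21 2-(benzyloxy)-6-fluoro-3,4-dimethoxybenzoic acid
Conditions: NaClO2, NaH2PO4, 2-methyl-2-butene, t-BuOH/H2O, rt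
Reagents that add atoms: sodium chlorite, [Na+].[O-]Cl=O
Why: Pinnick oxidation of the aldehyde, with 2-methyl-2-butene trapping hypochlorous acid so that the electron-rich ring is not chlorinated.

Step 12
Reactants: 21 2-(benzyloxy)-6-fluoro-3,4-dimethoxybenzoic acid
Product: 22 2-(benzyloxy)-6-fluoro-3,4-dimethoxybenzoyl chloride
Conditions: (COCl)2, DMF (cat.), CH2Cl2, 0 °C → rt; evaporation, used crude
Reagents that add atoms: oxalyl chloride, O=C(Cl)C(Cl)=O
Why: Acid chloride formation through the catalytic chloroiminium (Vilsmeier-type) activator, under conditions that leave the benzyl ether and aryl fluoride untouched.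

Step 13
Reactants: 13 the ring-B silyloxy acid; 22 the ring-A 2-fluoroaroyl chloride
Product: 26 (2R,3R)-5-(benzyloxy)-2-[2,5-bis(benzyloxy)-4-methoxyphenyl]-3,6,7-trimethoxychroman-4-one, via mixed anhydride 23 (not isolated), via fluoro ketone 24 (not isolated), via cis epimer 25 (not isolated)
Conditions: DBU, Ir[dF(CF3)ppy]2(dtbbpy)PF6 (cat.), NiCl2·DME (cat.), dtbbpy (cat.), 1,4-dioxane, blue LEDs, rt; then TBAF, THF, 0 °C → rt, same flask
Reagents that add atoms: none
Why: Acid 13 and aroyl chloride 22 form mixed anhydride 23; zerovalent nickel inserts into its aroyl C–O bond, single-electron oxidation of the divalent aroyl–nickel carboxylate by the photoexcited iridium complex releases CO2, and reductive elimination from the trivalent acyl(alkyl)nickel species makes the C3–C4 bond of ketone 24 (the closest known reaction type is the metallaphotoredox CO2 extrusion–recombination of α-alkoxy acid/acyl chloride pairs). Fluoride then unmasks the C2 alkoxide, which displaces the fluoride ortho to the new ketone by addition–elimination (intramolecular SNAr, a 6-exo-trig closure onto C8a) and so closes ring C through the O1–C8a bond. C2 is carried unchanged from 13, since no bond to it is made or broken. C3, scrambled at the radical stage, is set under thermodynamic control by C2: enolisation in the basic medium should funnel cis epimer 25 into the 2,3-trans isomer 26, with aryl and methoxy both equatorial. The step needs CO2 loss only on the α-alkoxy side (the aroyl carboxylate cannot decarboxylate), a C–F bond inert to nickel, and ring closure faster than retro-aldol cleavage. The last is secured by the ortho ketone, the two meta oxygens and the out-of-plane C6 methoxy group, which together leave C8a activated.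

Step 14
Reactants: 26 the tri-O-benzyl flavanone
Product: 27 (2R,3R)-2-(2,5-dihydroxy-4-methoxyphenyl)-5-hydroxy-3,6,7-trimethoxychroman-4-one (CNP0257825.1)
Conditions: H2 (1 atm), Pd/C, EtOAc/MeOH, rt; work-up under argon
Reagents that add atoms: none
Why: Hydrogenolysis of the three aryl benzyl ethers over palladium under neutral conditions should leave the ketone, the methyl ethers and both stereocentres untouched.

**Compound list**

1 | 2-methoxybenzene-1,4-diol (methoxyhydroquinone) | COc1cc(O)ccc1O | starting material
2 | 1,4-bis(benzyloxy)-2-methoxybenzene | COc1cc(OCc2ccccc2)ccc1OCc1ccccc1 | intermediate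
3 | [2,5-bis(benzyloxy)-4-methoxybenzylidene]dimethyliminium chloride (formed in step 2, not isolated) | COc1cc(OCc2ccccc2)c(C=[N+](C)C)cc1OCc1ccccc1.[Cl-] | intermediate
4 | 2,5-bis(benzyloxy)-4-methoxybenzaldehyde | COc1cc(OCc2ccccc2)c(C=O)cc1OCc1ccccc1 | intermediate
5 | (S)-4-benzyloxazolidin-2-one | O=C1N[C@@H](Cc2ccccc2)CO1 | starting material
6 | methoxyacetyl chloride | COCC(Cl)=O | starting material
7 | lithium (S)-4-benzyl-2-oxooxazolidin-3-ide (formed in step 3, not isolated) | [Li+].O=C1[N-][C@@H](Cc2ccccc2)CO1 | intermediate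
8 | (S)-4-benzyl-3-(2-methoxyacetyl)oxazolidin-2-one | COCC(=O)N1[C@@H](Cc2ccccc2)COC1=O | intermediate
9 | (Z)-dibutylboron enolate of 8 (formed in step 4, not isolated) | CO/C=C(\OB(CCCC)CCCC)N1[C@@H](Cc2ccccc2)COC1=O | intermediate
10 | (S)-4-benzyl-3-{(2S,3R)-3-[2,5-bis(benzyloxy)-4-methoxyphenyl]-3-hydroxy-2-methoxypropanoyl}oxazolidin-2-one | COc1cc(OCc2ccccc2)c([C@@H](O)[C@H](OC)C(=O)N2[C@@H](Cc3ccccc3)COC2=O)cc1OCc1ccccc1 | intermediate
11 | (S)-4-benzyl-3-{(2S,3R)-3-[2,5-bis(benzyloxy)-4-methoxyphenyl]-3-[(tert-butyldimethylsilyl)oxy]-2-methoxypropanoyl}oxazolidin-2-one | COc1cc(OCc2ccccc2)c([C@@H](O[Si](C)(C)C(C)(C)C)[C@H](OC)C(=O)N2[C@@H](Cc3ccccc3)COC2=O)cc1OCc1ccccc1 | intermediate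
12 | (2S,3R)-3-[2,5-bis(benzyloxy)-4-methoxyphenyl]-3-[(tert-butyldimethylsilyl)oxy]-2-methoxypropaneperoxoic acid (formed in step 6, not isolated) | COc1cc(OCc2ccccc2)c([C@@H](O[Si](C)(C)C(C)(C)C)[C@H](OC)C(=O)OO)cc1OCc1ccccc1 | intermediate
13 | (2S,3R)-3-[2,5-bis(benzyloxy)-4-methoxyphenyl]-3-[(tert-butyldimethylsilyl)oxy]-2-methoxypropanoic acid | COc1cc(OCc2ccccc2)c([C@@H](O[Si](C)(C)C(C)(C)C)[C@H](OC)C(=O)O)cc1OCc1ccccc1 | intermediate
14 | 3,4,5-trimethoxyaniline | COc1cc(N)cc(OC)c1OC | starting material
15 | 3,4,5-trimethoxybenzenediazonium fluoride (formed in step 7, not isolated) | COc1cc([N+]#N)cc(OC)c1OC.[F-] | intermediate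
16 | 5-fluoro-1,2,3-trimethoxybenzene | COc1cc(F)cc(OC)c1OC | intermediate
17 | (6-fluoro-2,3,4-trimethoxyphenyl)lithium (formed in step 8, not isolated) | [Li]c1c(F)cc(OC)c(OC)c1OC | intermediate
18 | 6-fluoro-2,3,4-trimethoxybenzaldehyde | COc1cc(F)c(C=O)c(OC)c1OC | intermediate
19 | 6-fluoro-2-hydroxy-3,4-dimethoxybenzaldehyde | COc1cc(F)c(C=O)c(O)c1OC | intermediate
20 | 2-(benzyloxy)-6-fluoro-3,4-dimethoxybenzaldehyde | COc1cc(F)c(C=O)c(OCc2ccccc2)c1OC | intermediate
21 | 2-(benzyloxy)-6-fluoro-3,4-dimethoxybenzoic acid | COc1cc(F)c(C(=O)O)c(OCc2ccccc2)c1OC | intermediate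
22 | 2-(benzyloxy)-6-fluoro-3,4-dimethoxybenzoyl chloride | COc1cc(F)c(C(Cl)=O)c(OCc2ccccc2)c1OC | intermediate
23 | mixed anhydride of acid 13 and acid 21 (formed in step 13, not isolated) | COc1cc(OCc2ccccc2)c([C@@H](O[Si](C)(C)C(C)(C)C)[C@H](OC)C(=O)OC(=O)c2c(F)cc(OC)c(OC)c2OCc2ccccc2)cc1OCc1ccccc1 | intermediate
24 | (3R)-1-[2-(benzyloxy)-6-fluoro-3,4-dimethoxyphenyl]-3-[2,5-bis(benzyloxy)-4-methoxyphenyl]-3-[(tert-butyldimethylsilyl)oxy]-2-methoxypropan-1-one, both C2 epimers (formed in step 13, not isolated) | COc1cc(OCc2ccccc2)c([C@@H](O[Si](C)(C)C(C)(C)C)C(OC)C(=O)c2c(F)cc(OC)c(OC)c2OCc2ccccc2)cc1OCc1ccccc1 | intermediate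
25 | (2R,3S)-5-(benzyloxy)-2-[2,5-bis(benzyloxy)-4-methoxyphenyl]-3,6,7-trimethoxychroman-4-one, the 2,3-cis epimer (formed in step 13, not isolated) | COc1cc(OCc5ccccc5)c([C@H]2Oc3cc(OC)c(OC)c(OCc4ccccc4)c3C(=O)[C@H]2OC)cc1OCc1ccccc1 | intermediate
26 | (2R,3R)-5-(benzyloxy)-2-[2,5-bis(benzyloxy)-4-methoxyphenyl]-3,6,7-trimethoxychroman-4-one | COc1cc(OCc5ccccc5)c([C@H]2Oc3cc(OC)c(OC)c(OCc4ccccc4)c3C(=O)[C@@H]2OC)cc1OCc1ccccc1 | intermediate
27 | (2R,3R)-2-(2,5-dihydroxy-4-methoxyphenyl)-5-hydroxy-3,6,7-trimethoxychroman-4-one | COc1cc(O)c([C@H]2Oc3cc(OC)c(OC)c(O)c3C(=O)[C@@H]2OC)cc1O | target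

**Step count and risks**

Total step count: 14. Longest linear sequence: 8 steps (steps 7 to 14).

Steps most likely to fail:

1. Step 13. The α-methoxyalkyl radical may be lost to hydrogen abstraction instead of being captured by the hindered aroyl–nickel species, or the photocatalyst may oxidise the electron-rich ring B; in the second stage, retro-aldol cleavage of the unmasked alkoxide may compete with ring closure. The fallback sets out from 13 and 16 and comes back to the route at 27. Acid 13 is condensed with N,O-dimethylhydroxylamine hydrochloride (EDC·HCl, HOBt, iPr2NEt, CH2Cl2) to the N-methoxy-N-methylamide F1. Aryllithium 17, generated from 16 as in step 8, is added to F1 at −78 °C (Weinreb ketone synthesis; the bond made is now C4–C4a, C3–C4 coming from the amide) to give the fluoro ketone F2. TBAF in THF then closes ring C by the same intramolecular SNAr, with equilibration at C3, to the 5-O-methyl flavanone F3. BCl3 with pentamethylbenzene in CH2Cl2 at −78 °C removes both benzyl ethers and, through chelation to the C4 carbonyl, the 5-O-methyl group, giving 27.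

2. Step 7. Thermal loss of nitrogen from the electron-rich diazonium ion may be diverted to hydrolysis, reduction and tar formation. The fallback sets out from 14 and comes back at 16. Diazotisation of 14 and treatment with CuBr (Sandmeyer reaction) gives 5-bromo-1,2,3-trimethoxybenzene F4, which is also a commercial compound. Bromine–lithium exchange (n-BuLi, THF, −78 °C) and electrophilic fluorination with N-fluorobenzenesulfonimide then give 16.

3. Step 14. Hydrogenolytic cleavage of the doubly activated benzylic C2–O1 bond (opening of ring C) may compete with debenzylation, and the freed hydroquinone may oxidise in air during work-up. The fallback sets out from 26 and comes back at 27: non-reductive debenzylation with BCl3 and pentamethylbenzene in CH2Cl2 at −78 °C, followed by a methanol quench under argon. No new compound is made (F0).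

**Further compounds**

F1 | step 13 | (2S,3R)-3-[2,5-bis(benzyloxy)-4-methoxyphenyl]-3-[(tert-butyldimethylsilyl)oxy]-N,2-dimethoxy-N-methylpropanamide | COc1cc(OCc2ccccc2)c([C@@H](O[Si](C)(C)C(C)(C)C)[C@H](OC)C(=O)N(C)OC)cc1OCc1ccccc1
F2 | step 13 | (2S,3R)-3-[2,5-bis(benzyloxy)-4-methoxyphenyl]-3-[(tert-butyldimethylsilyl)oxy]-1-(6-fluoro-2,3,4-trimethoxyphenyl)-2-methoxypropan-1-one | COc1cc(OCc2ccccc2)c([C@@H](O[Si](C)(C)C(C)(C)C)[C@H](OC)C(=O)c2c(F)cc(OC)c(OC)c2OC)cc1OCc1ccccc1
F3 | step 13 | (2R,3R)-2-[2,5-bis(benzyloxy)-4-methoxyphenyl]-3,5,6,7-tetramethoxychroman-4-one | COc1cc(OCc5ccccc5)c([C@H]2Oc3cc(OC)c(OC)c(OC)c3C(=O)[C@@H]2OC)cc1OCc1ccccc1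
F4 | step 7 | 5-bromo-1,2,3-trimethoxybenzene | COc1cc(Br)cc(OC)c1OC
F0 | step 14 | none | none
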